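**Plan**

Numbering used below: ring A = C1–C6 (C2=C3, CH3 on C3, OAc on C4); ring B = C6, C7 (CH3), C8 (OAc), C9, C10, C1; side chain C10=C11(CH3)–C12H2OCHO.
Retrosynthesis: the three esters are removed and C4 is taken back to a ketone; ring B is then cut at C1–C10. C1 is the γ-carbon of the ring-A enone (C4=O, C2=C3) and is doubly allylic to the exocyclic C10=C11, so ring B is the retron of a γ-alkenylation of a ring-A dienol ether by a C10 alkenyl triflate. Further cuts: C8–C9 (aldol) and ring A at C5–C6 (Michael) and C2=C3 (aldol condensation).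
Forward: ring A is made first by an organocatalytic Michael/aldol annulation; the side chain is joined by an acetoacetate-dianion aldol; a temporary δ-lactone (O8–C12) locks the C10=C11 geometry during triflation and is then reduced open; ring B is closed last with palladium.
Stereochemistry: C7 is bought (Roche ester); C6 comes from the prolinol catalyst; C8 from Felkin–Anh addition next to C7; C1 from the forced cis ring fusion; C4 from convex-face hydride delivery; the E-alkene from the lactone ring.
The esters are differentiated at the end: formate on the primary alcohol, acetates on both secondary alcohols.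

Key step: step 11

**Route**

Step 1
Reactants: 1 methyl (R)-3-hydroxy-2-methylpropanoate
Product: 2 methyl (R)-3-[(tert-butyldiphenylsilyl)oxy]-2-methylpropanoate
Conditions: TBDPSCl, imidazole, CH2Cl2, 0 to 23 °C
Reagents that add atoms: tert-butyl(chloro)diphenylsilane, CC(C)(C)[Si](Cl)(c1ccccc1)c1ccccc1
Why: Silylation of the primary alcohol gives an acid-tolerant ether that should survive the acidic annulation of step 4; the stereocenter (future C7) is untouched.

Step 2
Reactants: 2 methyl (R)-3-[(tert-butyldiphenylsilyl)oxy]-2-methylpropanoate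
Product: 3 (R)-3-[(tert-butyldiphenylsilyl)oxy]-2-methylpropanal
Conditions: i-Bu2AlH (1.05 equiv), CH2Cl2, −78 °C; aq. KNaC4H4O6
Reagents that add atoms: none
Why: Partial ester reduction through the tetrahedral aluminate, stable at −78 °C, should stop at the aldehyde, which is used at once to avoid α-epimerisation.

Step 3
Reactants: 3 (R)-3-[(tert-butyldiphenylsilyl)oxy]-2-methylpropanal, 4 (triphenylphosphoranylidene)acetaldehyde
Product: 5 (S,E)-5-[(tert-butyldiphenylsilyl)oxy]-4-methylpent-2-enal
Conditions: toluene, 80 °C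
Reagents that add atoms: none
Why: Wittig olefination with the stabilised formyl ylide should give the E-enal (C2, C1, C6) under neutral conditions that leave the adjacent stereocenter intact.

Step 4
Reactants: 5 (S,E)-5-[(tert-butyldiphenylsilyl)oxy]-4-methylpent-2-enal, 6 tert-butyl 3-oxopentanoate
Product: 8 (S)-5-[(S)-1-((tert-butyldiphenylsilyl)oxy)propan-2-yl]-2-methylcyclohex-2-en-1-one, via Michael adduct 7 (not isolated)
Conditions: (R)-2-[diphenyl(trimethylsilyloxy)methyl]pyrrolidine (10 mol %), neat, 23 °C; then TsOH·H2O (20 mol %), toluene, 80 °C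
Reagents that add atoms: none
Why: Iminium-catalysed Michael addition of the β-keto ester (the (R)-catalyst shields one face of the enal β-carbon and so sets C6), followed by acid-promoted intramolecular aldol condensation, tert-butyl ester cleavage and decarboxylation (a Robinson-type annulation), should give ring A as a 2-methyl-5-substituted cyclohexenone.

Step 5
Reactants: 8 (S)-5-[(S)-1-((tert-butyldiphenylsilyl)oxy)propan-2-yl]-2-methylcyclohex-2-en-1-one
Product: 9 (S)-5-[(S)-1-hydroxypropan-2-yl]-2-methylcyclohex-2-en-1-one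
Conditions: Bu4NF, THF, 0 °C
Reagents that add atoms: none
Why: Fluoride desilylation frees the primary alcohol; the enone and both stereocenters should be inert.

Step 6
Reactants: 9 (S)-5-[(S)-1-hydroxypropan-2-yl]-2-methylcyclohex-2-en-1-one
Product: 10 (S)-2-[(S)-4-methyl-5-oxocyclohex-3-en-1-yl]propanal
Conditions: Dess–Martin periodinane, CH2Cl2, 0 °C; used crude
Reagents that add atoms: none
Why: Dess–Martin oxidation under near-neutral conditions should give the C8 aldehyde without epimerising C7.

Step 7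
Reactants: 10 (S)-2-[(S)-4-methyl-5-oxocyclohex-3-en-1-yl]propanal, 11 ethyl 2-methyl-3-oxobutanoate
Product: 14 (S)-4-hydroxy-3-methyl-6-[(S)-1-((S)-4-methyl-5-oxocyclohex-3-en-1-yl)ethyl]-5,6-dihydro-2H-pyran-2-one, via acetoacetate dianion 12 (not isolated), via aldol adduct 13 (not isolated)
Conditions: 11, NaH then n-BuLi, THF, 0 °C; 10, −78 °C; then 1 M aq. NaOH, 23 °C; aq. HCl to pH 2
Reagents that add atoms: none
Why: Weiler dianion aldol addition through the γ-carbon should be selective for the aldehyde over the ring ketone and follow Felkin–Anh control (nucleophile anti to the ring at C7), giving the 7,8-syn carbinol; base-mediated lactonisation then ties O8 to C12 in a six-membered ring.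

Step 8
Reactants: 14 (S)-4-hydroxy-3-methyl-6-[(S)-1-((S)-4-methyl-5-oxocyclohex-3-en-1-yl)ethyl]-5,6-dihydro-2H-pyran-2-one
Product: 15 (S)-3-methyl-6-[(S)-1-((S)-4-methyl-5-oxocyclohex-3-en-1-yl)ethyl]-2-oxo-5,6-dihydro-2H-pyran-4-yl trifluoromethanesulfonate
Conditions: Tf2O, Et3N, CH2Cl2, −78 °C
Reagents that add atoms: trifluoromethanesulfonic anhydride, O=S(=O)(OS(=O)(=O)C(F)(F)F)C(F)(F)F
Why: O-Triflation of the acidic cyclic β-keto lactone gives the C10 alkenyl triflate; because C10=C11 lies inside the lactone ring, C9 and C12 are necessarily cis and the triflate is cis to the C11 methyl.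

Step 9
Reactants: 15 (S)-3-methyl-6-[(S)-1-((S)-4-methyl-5-oxocyclohex-3-en-1-yl)ethyl]-2-oxo-5,6-dihydro-2H-pyran-4-yl trifluoromethanesulfonate
Product: 16 (S)-6-[(S)-1-((R)-5-((tert-butyldimethylsilyl)oxy)-4-methylcyclohexa-2,4-dien-1-yl)ethyl]-3-methyl-2-oxo-5,6-dihydro-2H-pyran-4-yl trifluoromethanesulfonate
Conditions: TBSOTf, Et3N, CH2Cl2, 0 to 23 °C
Reagents that add atoms: tert-butyldimethylsilyl trifluoromethanesulfonate, CC(C)(C)[Si](C)(C)OS(=O)(=O)C(F)(F)F
Why: Soft enol silylation under equilibrating conditions should remove a C1 proton and give the through-conjugated 1-siloxy-1,3-diene (C4(OSi)=C3–C2=C1), as in the thermodynamic enol silylation of steroidal 4-en-3-ones; it masks the C4 ketone for step 10 and marks C1 for step 11.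

Step 10
Reactants: 16 (S)-6-[(S)-1-((R)-5-((tert-butyldimethylsilyl)oxy)-4-methylcyclohexa-2,4-dien-1-yl)ethyl]-3-methyl-2-oxo-5,6-dihydro-2H-pyran-4-yl trifluoromethanesulfonate
Product: 17 (2E,5S,6S)-6-[(1R)-5-((tert-butyldimethylsilyl)oxy)-4-methylcyclohexa-2,4-dien-1-yl]-1,5-dihydroxy-2-methylhept-2-en-3-yl trifluoromethanesulfonate
Conditions: i-Bu2AlH (4 equiv), CH2Cl2, −78 to −20 °C; aq. KNaC4H4O6
Reagents that add atoms: none
Why: 1,2-Reduction of the unsaturated lactone through the lactol to the diol opens the temporary ring with the alkene geometry retained and brings C12 to the alcohol level; the silyl dienol ether and the alkenyl triflate should not be reduced at low temperature.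

Step 11
Reactants: 17 (2E,5S,6S)-6-[(1R)-5-((tert-butyldimethylsilyl)oxy)-4-methylcyclohexa-2,4-dien-1-yl]-1,5-dihydroxy-2-methylhept-2-en-3-yl trifluoromethanesulfonate
Product: 18 (4aR,7S,8S,8aR)-7-hydroxy-5-[(E)-1-hydroxypropan-2-ylidene]-3,8-dimethyl-4a,5,6,7,8,8a-hexahydronaphthalen-2(1H)-one
Conditions: Pd(OAc)2 (10 mol %), Ph2P(CH2)3PPh2 (12 mol %), KOAc (2 equiv), DMF, 60 °C
Reagents that add atoms: none
Why: Proposed new method: oxidative addition of the alkenyl triflate to zerovalent palladium should give a cationic alkenylpalladium species with the C10=C11 geometry retained; this inserts syn into the distal C1=C2 bond of the siloxydiene, and the resulting 1-siloxy-π-allylpalladium (C2–C3–C4) is desilylated by acetate to release the C4 enone and zerovalent palladium, so no β-hydride elimination is needed. The closest known reaction types are the intramolecular Heck cyclisation of alkenyl triflates onto cycloalkenes and the palladium-catalysed γ-arylation of silyl dienolates. Ring B is closed in the 6-exo-trig mode by formation of the C1–C10 bond. The one new stereocenter, C1, is controlled by the tether: the C6 side chain can deliver palladium only to the face of C1=C2 that it occupies, so the ring fusion must be cis (H-1 and H-6 syn), relayed from C6. The step needs C1 rather than C5 regioselectivity, which the regiodefined linear dienol ether secures (only the C1=C2 and C3=C4 π-bonds are present, attack at C2 would be 7-endo, and C3 cannot be reached). It also needs retention of alkene geometry, which stereospecific oxidative addition and insertion provide.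

Step 12
Reactants: 18 (4aR,7S,8S,8aR)-7-hydroxy-5-[(E)-1-hydroxypropan-2-ylidene]-3,8-dimethyl-4a,5,6,7,8,8a-hexahydronaphthalen-2(1H)-one
Product: 19 (2S,4aR,7S,8S,8aR)-5-[(E)-1-hydroxypropan-2-ylidene]-3,8-dimethyl-1,2,4a,5,6,7,8,8a-octahydronaphthalene-2,7-diol
Conditions: NaBH4, CeCl3·7H2O, MeOH, −78 °C
Reagents that add atoms: none
Why: Luche 1,2-reduction of the enone; both ring-B bonds at C1 and C6 sit on one face of ring A, so hydride should arrive from the open convex face and place the C4 hydroxyl cis to the C6–C7 bond (the cis-carveol relationship).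

Step 13
Reactants: 19 (2S,4aR,7S,8S,8aR)-5-[(E)-1-hydroxypropan-2-ylidene]-3,8-dimethyl-1,2,4a,5,6,7,8,8a-octahydronaphthalene-2,7-diol
Product: 20 (E)-2-[(4aR,6S,7S,8aR)-6-hydroxy-7-... see list] 2-[(2S,4aR,7S,8S,8aR)-2,7-dihydroxy-3,8-dimethyl-octahydronaphthalen-5-ylidene]propyl formate
Conditions: HCO2Ac (1.05 equiv), pyridine, CH2Cl2, −40 °C
Reagents that add atoms: acetic formic anhydride, CC(=O)OC=O
Why: Formyl transfer from the mixed anhydride is fast at low temperature and should select the unhindered primary allylic alcohol over the two hindered secondary ones (chemoselective O-formylation).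

Step 14
Reactants: 20 2-[(2S,4aR,7S,8S,8aR)-2,7-dihydroxy-3,8-dimethyl-octahydronaphthalen-5-ylidene]propyl formate
Product: 21 (2S,4aR,7S,8S,8aR)-5-[(E)-1-(formyloxy)propan-2-ylidene]-3,8-dimethyl-1,2,4a,5,6,7,8,8a-octahydronaphthalene-2,7-diyl diacetate (target)
Conditions: Ac2O, pyridine, DMAP (cat.), CH2Cl2, 0 to 23 °C
Reagents that add atoms: acetic anhydride, CC(=O)OC(C)=O
Why: DMAP-catalysed acetylation of both secondary alcohols with retention at C4 and C8; the formate should be stable to these non-nucleophilic, anhydrous conditions.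

**Compound list**

1 | methyl (R)-3-hydroxy-2-methylpropanoate | COC(=O)[C@H](C)CO | starting material
2 | methyl (R)-3-[(tert-butyldiphenylsilyl)oxy]-2-methylpropanoate | COC(=O)[C@H](C)CO[Si](c1ccccc1)(c1ccccc1)C(C)(C)C | intermediate
3 | (R)-3-[(tert-butyldiphenylsilyl)oxy]-2-methylpropanal | O=C[C@H](C)CO[Si](c1ccccc1)(c1ccccc1)C(C)(C)C | intermediate
4 | (triphenylphosphoranylidene)acetaldehyde | O=CC=P(c1ccccc1)(c1ccccc1)c1ccccc1 | starting material
5 | (S,E)-5-[(tert-butyldiphenylsilyl)oxy]-4-methylpent-2-enal | O=C/C=C/[C@H](C)CO[Si](c1ccccc1)(c1ccccc1)C(C)(C)C | intermediate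
6 | tert-butyl 3-oxopentanoate | CCC(=O)CC(=O)OC(C)(C)C | starting material
7 | tert-butyl (3R,4S)-5-[(tert-butyldiphenylsilyl)oxy]-4-methyl-3-(2-oxoethyl)-2-propanoylpentanoate (both C2 epimers) | CCC(=O)C(C(=O)OC(C)(C)C)[C@H](CC=O)[C@H](C)CO[Si](c1ccccc1)(c1ccccc1)C(C)(C)C | intermediate
8 | (S)-5-[(S)-1-((tert-butyldiphenylsilyl)oxy)propan-2-yl]-2-methylcyclohex-2-en-1-one | CC1=CC[C@H]([C@H](C)CO[Si](c2ccccc2)(c2ccccc2)C(C)(C)C)CC1=O | intermediate
9 | (S)-5-[(S)-1-hydroxypropan-2-yl]-2-methylcyclohex-2-en-1-one | CC1=CC[C@H]([C@H](C)CO)CC1=O | intermediate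
10 | (S)-2-[(S)-4-methyl-5-oxocyclohex-3-en-1-yl]propanal | CC1=CC[C@H]([C@H](C)C=O)CC1=O | intermediate
11 | ethyl 2-methyl-3-oxobutanoate | CCOC(=O)C(C)C(C)=O | starting material
12 | lithium sodium dianion of ethyl 2-methyl-3-oxobutanoate | C=C([O-])C(C)=C([O-])OCC.[Li+].[Na+] | intermediate
13 | ethyl (5S,6S)-5-hydroxy-2-methyl-6-[(S)-4-methyl-5-oxocyclohex-3-en-1-yl]-3-oxoheptanoate (both C2 epimers) | CC1=CC[C@H]([C@H](C)[C@@H](O)CC(=O)C(C)C(=O)OCC)CC1=O | intermediate
14 | (S)-4-hydroxy-3-methyl-6-[(S)-1-((S)-4-methyl-5-oxocyclohex-3-en-1-yl)ethyl]-5,6-dihydro-2H-pyran-2-one | CC1=CC[C@H]([C@H](C)[C@@H]2CC(O)=C(C)C(=O)O2)CC1=O | intermediate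
15 | (S)-3-methyl-6-[(S)-1-((S)-4-methyl-5-oxocyclohex-3-en-1-yl)ethyl]-2-oxo-5,6-dihydro-2H-pyran-4-yl trifluoromethanesulfonate | CC1=CC[C@H]([C@H](C)[C@@H]2CC(OS(=O)(=O)C(F)(F)F)=C(C)C(=O)O2)CC1=O | intermediate
16 | (S)-6-[(S)-1-((R)-5-((tert-butyldimethylsilyl)oxy)-4-methylcyclohexa-2,4-dien-1-yl)ethyl]-3-methyl-2-oxo-5,6-dihydro-2H-pyran-4-yl trifluoromethanesulfonate | CC1=C(O[Si](C)(C)C(C)(C)C)C[C@@H]([C@H](C)[C@@H]2CC(OS(=O)(=O)C(F)(F)F)=C(C)C(=O)O2)C=C1 | intermediate
17 | (2E,5S,6S)-6-[(1R)-5-((tert-butyldimethylsilyl)oxy)-4-methylcyclohexa-2,4-dien-1-yl]-1,5-dihydroxy-2-methylhept-2-en-3-yl trifluoromethanesulfonate | CC1=C(O[Si](C)(C)C(C)(C)C)C[C@@H]([C@H](C)[C@@H](O)C/C(OS(=O)(=O)C(F)(F)F)=C(/C)CO)C=C1 | intermediate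
18 | (4aR,7S,8S,8aR)-7-hydroxy-5-[(E)-1-hydroxypropan-2-ylidene]-3,8-dimethyl-4a,5,6,7,8,8a-hexahydronaphthalen-2(1H)-one | O=C1C[C@H]2[C@H](C)[C@@H](O)C/C(=C(/C)CO)[C@H]2C=C1C | intermediate
19 | (2S,4aR,7S,8S,8aR)-5-[(E)-1-hydroxypropan-2-ylidene]-3,8-dimethyl-1,2,4a,5,6,7,8,8a-octahydronaphthalene-2,7-diol | O[C@H]1C[C@H]2[C@H](C)[C@@H](O)C/C(=C(/C)CO)[C@H]2C=C1C | intermediate
20 | 2-[(2S,4aR,7S,8S,8aR)-2,7-dihydroxy-3,8-dimethyl-octahydronaphthalen-5-ylidene]propyl formate (E-alkene, 1,2,4a,5,6,7,8,8a-octahydro) | O[C@H]1C[C@H]2[C@H](C)[C@@H](O)C/C(=C(/C)COC=O)[C@H]2C=C1C | intermediate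
21 | (2S,4aR,7S,8S,8aR)-5-[(E)-1-(formyloxy)propan-2-ylidene]-3,8-dimethyl-1,2,4a,5,6,7,8,8a-octahydronaphthalene-2,7-diyl diacetate | CC(=O)O[C@H]1C[C@H]2[C@H](C)[C@@H](OC(C)=O)C/C(=C(/C)COC=O)[C@H]2C=C1C | target

**Step count and risks**

Total steps: 14. Longest linear sequence: 14 (from 1; 4, 6 and 11 are bought).

Steps most likely to fail:

1. Step 11 (proposed new method). The alkenylpalladium species may fail to insert into the siloxydiene before the dienol ether is protodesilylated back to the unreactive conjugated enone, silyl transfer to the free hydroxyls may compete, or β-hydride loss toward C9 may give an allene. Fallback by known chemistry, setting out from 17: fluoride desilylation with kinetic α-protonation (Bu4NF, AcOH, THF, −78 °C) should give the β,γ-unsaturated ketone (2E,5S,6S)-1,5-dihydroxy-2-methyl-6-[(1R)-4-methyl-5-oxocyclohex-2-en-1-yl]hept-2-en-3-yl trifluoromethanesulfonate F1. A classical intramolecular Heck cyclisation (Pd(OAc)2, PPh3, Ag2CO3, MeCN, 70 °C; 6-exo-trig onto the isolated C1=C2 bond, then β-hydride elimination toward the epimerisable C3) should give the conjugated enone and come back to the route at 18.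

2. Step 9. Enol silylation may follow the kinetic α′-deprotonation at C5 and give the cross-conjugated 2-siloxydiene, which would direct ring closure to the wrong carbon. Fallback setting out from 15: classical thermodynamic enol acetylation (isopropenyl acetate, TsOH cat., reflux), as used for steroidal 4-en-3-ones, should give the linear dienyl acetate (5R)-2-methyl-5-{(1S)-1-[(2S)-5-methyl-6-oxo-4-(trifluoromethylsulfonyloxy)-3,6-dihydro-2H-pyran-2-yl]ethyl}cyclohexa-1,3-dien-1-yl acetate F2. Reduction with i-Bu2AlH (which opens the lactone to the diol and cleaves the enol acetate to an aluminium dienolate), followed by kinetic protonation with AcOH at −78 °C, should give the β,γ-unsaturated ketone F1. The Heck cyclisation described above then returns to the route at 18.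

3. Step 4. The γ-stereocenter of enal 5 may epimerise through dienamine formation with the amine catalyst, and catalyst and substrate facial preferences may be mismatched, eroding the C6/C7 relationship. Fallback setting out from 3: Horner–Wadsworth–Emmons olefination ((EtO)2P(O)CH2CO2Et, LiCl, i-Pr2NEt, MeCN) should give ethyl (S,E)-5-[(tert-butyldiphenylsilyl)oxy]-4-methylpent-2-enoate F3. Conjugate allylation (allylmagnesium bromide, CuBr·SMe2, Me3SiCl, THF, −78 °C; addition anti to the γ-methyl by the modified Felkin–Anh model) should give ethyl (S)-3-[(S)-1-((tert-butyldiphenylsilyl)oxy)propan-2-yl]hex-5-enoate F4. Amidation (MeNH(OMe)·HCl, i-PrMgCl) should give (S)-3-[(S)-1-((tert-butyldiphenylsilyl)oxy)propan-2-yl]-N-methoxy-N-methylhex-5-enamide F5. Isopropenylmagnesium bromide should give (S)-5-[(S)-1-((tert-butyldiphenylsilyl)oxy)propan-2-yl]-2-methylocta-1,7-dien-3-one F6. Ring-closing metathesis with the second-generation Grubbs catalyst (CH2Cl2, 40 °C) closes ring A and comes back to the route at 8.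

**Further compounds**

F1 | step 11 | (2E,5S,6S)-1,5-dihydroxy-2-methyl-6-[(1R)-4-methyl-5-oxocyclohex-2-en-1-yl]hept-2-en-3-yl trifluoromethanesulfonate | CC1C=C[C@H]([C@H](C)[C@@H](O)C/C(OS(=O)(=O)C(F)(F)F)=C(/C)CO)CC1=O
F2 | step 9 | (5R)-2-methyl-5-{(1S)-1-[(2S)-5-methyl-6-oxo-4-(trifluoromethylsulfonyloxy)-3,6-dihydro-2H-pyran-2-yl]ethyl}cyclohexa-1,3-dien-1-yl acetate | CC1=C(OC(C)=O)C[C@@H]([C@H](C)[C@@H]2CC(OS(=O)(=O)C(F)(F)F)=C(C)C(=O)O2)C=C1
F3 | step 4 | ethyl (S,E)-5-[(tert-butyldiphenylsilyl)oxy]-4-methylpent-2-enoate | CCOC(=O)/C=C/[C@H](C)CO[Si](c1ccccc1)(c1ccccc1)C(C)(C)C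
F4 | step 4 | ethyl (S)-3-[(S)-1-((tert-butyldiphenylsilyl)oxy)propan-2-yl]hex-5-enoate | CCOC(=O)C[C@H](CC=C)[C@H](C)CO[Si](c1ccccc1)(c1ccccc1)C(C)(C)C
F5 | step 4 | (S)-3-[(S)-1-((tert-butyldiphenylsilyl)oxy)propan-2-yl]-N-methoxy-N-methylhex-5-enamide | CON(C)C(=O)C[C@H](CC=C)[C@H](C)CO[Si](c1ccccc1)(c1ccccc1)C(C)(C)C
F6 | step 4 | (S)-5-[(S)-1-((tert-butyldiphenylsilyl)oxy)propan-2-yl]-2-methylocta-1,7-dien-3-one | CC(=C)C(=O)C[C@H](CC=C)[C@H](C)CO[Si](c1ccccc1)(c1ccccc1)C(C)(C)C
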